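**Retrosynthetic overview**

1. The target is reached by acid methanolysis of its tris-MOM ether; rings A and B are bought as arenes, so ring C (the dihydropyranone) is the only ring formed.
2. Ring C is closed at C3–C4 by a Rh-catalysed enantioselective intramolecular hydroacylation of an achiral aldehyde enol ether: the formyl carbon becomes C4, the =CH2 carbon becomes C3, and the hydrogen goes to C2 (sets 2S).
3. Enabling feature: in ring C the ketone carbon C4 is joined to an unsubstituted CH2 (C3), and C2 carries H, the ring oxygen O1 and the ring-B aryl together. The array C4(=O)–C3H2–C2H(Ar)–O1 is therefore the formal adduct of an aryl aldehyde C–H bond across a 1-arylvinyl aryl ether; C2 is the only stereocentre, and C4a is flanked by two oxygenated carbons (non-enolisable aldehyde).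
4. The enol ether comes from the hindered ring-A phenol and a ring-B 1-bromoalkyne (base-mediated anti-hydrophenoxylation puts O on the future C2), followed by Pd/tin hydride removal of bromine.
5. Ring A: 2,4,6-trihydroxybenzaldehyde, bis-MOM, Pd O-tert-prenylation, ortho-Claisen (prenyl lands on the future C8 without ambiguity). Ring B: vanillin, MOM, dibromo-olefination, bromoalkyne.

Key step: step 10

Assumption: the sense of induction of the bisphosphine in step 10 cannot be predicted for this new substrate class. The enantiomer of DTBM-SEGPHOS is chosen, from what the first run shows, so that the 2S ketone is formed.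

**Route**

Step 1
Reactants: 1 2,4,6-trihydroxybenzaldehyde
Product: 2 2-hydroxy-4,6-bis(methoxymethoxy)benzaldehyde
Conditions: MOMCl (2.2 equiv), i-Pr2NEt, CH2Cl2, 0 °C to rt
Reagents that add atoms: chloromethyl methyl ether (MOMCl), COCCl
Why: Williamson-type acetalisation protects the 4-OH and one ortho-OH, while the second ortho-OH is held back by its hydrogen bond to the formyl group (chemoselective MOM protection).

Step 2
Reactants: 3 2-methylbut-3-en-2-ol
Product: 5 methyl 2-methylbut-3-en-2-yl carbonate, via lithium 2-methylbut-3-en-2-olate 4 (not isolated)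
Conditions: n-BuLi, THF, −78 °C; then ClCO2Me, −78 °C to 0 °C
Reagents that add atoms: methyl chloroformate, COC(=O)Cl; n-butyllithium, [Li]CCCC (supplies the lithium of 4 only)
Why: Deprotonation of the tertiary allylic alcohol and O-acylation of the alkoxide by the chloroformate should give the carbonate (alkoxide acylation).

Step 3
Reactants: 2 2-hydroxy-4,6-bis(methoxymethoxy)benzaldehyde; 5 methyl 2-methylbut-3-en-2-yl carbonate
Product: 6 2-[(2-methylbut-3-en-2-yl)oxy]-4,6-bis(methoxymethoxy)benzaldehyde
Conditions: Pd(PPh3)4 (3 mol %), 5 (1.5 equiv), THF, 0 °C to rt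
Reagents that add atoms: none
Why: Tsuji–Trost decarboxylative O-allylation, in which the phenoxide attacks the 1,1-dimethyl-π-allylpalladium ion pair at its more substituted terminus under kinetic control to give the tertiary (reverse-prenyl) ether.

Step 4
Reactants: 6 2-[(2-methylbut-3-en-2-yl)oxy]-4,6-bis(methoxymethoxy)benzaldehyde
Product: 8 2-hydroxy-4,6-bis(methoxymethoxy)-3-(3-methylbut-2-en-1-yl)benzaldehyde, via Claisen dienone 7 (not isolated)
Conditions: toluene, 120 °C (sealed tube)
Reagents that add atoms: none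
Why: The aromatic ortho-Claisen [3,3] rearrangement inverts the allyl unit, so the 1,1-dimethylallyl ether delivers a linear prenyl group to the only free ortho carbon, and tautomerisation of the dienone restores the chelated phenol.

Step 5
Reactants: 9 vanillin (4-hydroxy-3-methoxybenzaldehyde)
Product: 10 3-methoxy-4-(methoxymethoxy)benzaldehyde
Conditions: MOMCl, i-Pr2NEt, CH2Cl2, 0 °C to rt
Reagents that add atoms: chloromethyl methyl ether (MOMCl), COCCl
Why: Straightforward MOM protection of the single phenol (Williamson-type alkylation).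

Step 6
Reactants: 10 3-methoxy-4-(methoxymethoxy)benzaldehyde
Product: 11 4-(2,2-dibromoethenyl)-2-methoxy-1-(methoxymethoxy)benzene
Conditions: CBr4, PPh3, Zn dust, CH2Cl2, rt (ylide pre-formed); then 10, 0 °C to rt
Reagents that add atoms: carbon tetrabromide, BrC(Br)(Br)Br
Why: Corey–Fuchs dibromo-olefination with the zinc-generated ylide is a Wittig-type reaction under non-acidic conditions that spare the MOM acetal.

Step 7
Reactants: 11 4-(2,2-dibromoethenyl)-2-methoxy-1-(methoxymethoxy)benzene
Product: 12 4-(bromoethynyl)-2-methoxy-1-(methoxymethoxy)benzene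
Conditions: DBU, DMSO, rt
Reagents that add atoms: none
Why: E2 dehydrobromination of the 1,1-dibromoalkene (H anti to one Br) by the amidine base should stop cleanly at the 1-bromoalkyne.

Step 8
Reactants: 8 2-hydroxy-4,6-bis(methoxymethoxy)-3-(3-methylbut-2-en-1-yl)benzaldehyde; 12 4-(bromoethynyl)-2-methoxy-1-(methoxymethoxy)benzene
Product: 13 2-{[(Z)-2-bromo-1-[3-methoxy-4-(methoxymethoxy)phenyl]ethenyl]oxy}-4,6-bis(methoxymethoxy)-3-(3-methylbut-2-en-1-yl)benzaldehyde
Conditions: Cs2CO3, DMF, 90–110 °C
Reagents that add atoms: none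
Why: Base-mediated nucleophilic anti-hydrophenoxylation of a 1-bromoalkyne, in which the phenoxide adds to the aryl-bearing alkyne carbon (the vinyl anion is stabilised by bromine) and protonation trans to oxygen should give the Z-bromovinyl ether with oxygen on the future C2.

Step 9
Reactants: 13 2-{[(Z)-2-bromo-1-[3-methoxy-4-(methoxymethoxy)phenyl]ethenyl]oxy}-4,6-bis(methoxymethoxy)-3-(3-methylbut-2-en-1-yl)benzaldehyde
Product: 14 2-({1-[3-methoxy-4-(methoxymethoxy)phenyl]ethenyl}oxy)-4,6-bis(methoxymethoxy)-3-(3-methylbut-2-en-1-yl)benzaldehyde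
Conditions: Pd(PPh3)4 (5 mol %), Bu3SnH (1.3 equiv, slow addition), THF, rt
Reagents that add atoms: none
Why: Pd(0)-catalysed hydrostannolysis (hydrodehalogenation) of the vinyl bromide by oxidative addition, tin-to-palladium hydride transfer and C–H reductive elimination should leave the aldehyde, prenyl group and enol ether untouched.

Step 10
Reactants: 14 2-({1-[3-methoxy-4-(methoxymethoxy)phenyl]ethenyl}oxy)-4,6-bis(methoxymethoxy)-3-(3-methylbut-2-en-1-yl)benzaldehyde
Product: 15 (2S)-2-[3-methoxy-4-(methoxymethoxy)phenyl]-5,7-bis(methoxymethoxy)-8-(3-methylbut-2-en-1-yl)-2,3-dihydro-4H-chromen-4-one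
Conditions: [Rh(cod)Cl]2 (2.5 mol %), DTBM-SEGPHOS (5.5 mol %, used as whichever enantiomer delivers the 2S ketone), NaBArF4 (5 mol %), 1,4-dioxane (degassed), 60–80 °C
Reagents that add atoms: none
Why: Proposed new method: a cationic Rh(I)/chiral bisphosphine complex should insert into the formyl C–H bond of 14, the acyl rhodium hydride (held against decarbonylation by the flanking aryl ether and OMOM oxygens) should bind the pendant 1,1-disubstituted enol ether, transfer hydride to its aryl- and oxygen-bearing carbon, and reductively eliminate from the seven-membered acyl–alkyl rhodacycle to form the C3–C4 bond. The closest known reaction type is the Rh-catalysed enantioselective endo-hydroacylation of 1,1-disubstituted alkenes tethered to aryl and heteroaryl aldehydes (ortho-allylbenzaldehydes to 3-substituted tetralones, N-vinyl- and N-allylindole-2-carboxaldehydes to five- and six-membered ketones); what is new here is the O-linked 1-arylvinyl aryl ether as substrate class. The only ring formed, the dihydropyranone ring C, is closed in a 6-endo-trig sense, both alkene carbons ending in the ring as C2 and C3. The single new stereocentre C2 is set under catalyst control, the C2-symmetric ligand choosing the enantiotopic alkene face that receives the hydride. The step needs endo over exo regioselectivity, secured because the exo path would demand a tertiary benzylic alkyl rhodium and a quaternary centre, and chemoselectivity over the prenyl alkene, which is trisubstituted and meta to the formyl group and so cannot reach the metal intramolecularly; the enol ether has no allylic hydrogen, so alkene isomerisation cannot compete. The ketone forms under neutral conditions that should not epimerise C2 by retro-oxa-Michael ring opening.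

Step 11
Reactants: 15 (2S)-2-[3-methoxy-4-(methoxymethoxy)phenyl]-5,7-bis(methoxymethoxy)-8-(3-methylbut-2-en-1-yl)-2,3-dihydro-4H-chromen-4-one
Product: 16 (2S)-5,7-dihydroxy-2-(4-hydroxy-3-methoxyphenyl)-8-(3-methylbut-2-en-1-yl)-2,3-dihydro-4H-chromen-4-one
Conditions: aq HCl (3 M), MeOH, 45 °C
Reagents that add atoms: none
Why: Acid-catalysed acetal methanolysis should remove all three aryl MOM groups, while the C2 stereocentre (labile to base, not to mild acid) and the prenyl group should survive at this temperature.

**Compound list**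

1 | 2,4,6-trihydroxybenzaldehyde | O=Cc1c(O)cc(O)cc1O | starting material
2 | 2-hydroxy-4,6-bis(methoxymethoxy)benzaldehyde | O=Cc1c(O)cc(OCOC)cc1OCOC | intermediate
3 | 2-methylbut-3-en-2-ol | CC(C)(O)C=C | starting material
4 | lithium 2-methylbut-3-en-2-olate | [Li+].[O-]C(C)(C)C=C | intermediate
5 | methyl 2-methylbut-3-en-2-yl carbonate | COC(=O)OC(C)(C)C=C | intermediate
6 | 2-[(2-methylbut-3-en-2-yl)oxy]-4,6-bis(methoxymethoxy)benzaldehyde | O=Cc1c(OC(C)(C)C=C)cc(OCOC)cc1OCOC | intermediate
7 | 2,4-bis(methoxymethoxy)-5-(3-methylbut-2-en-1-yl)-6-oxocyclohexa-1,3-diene-1-carbaldehyde (racemic Claisen dienone) | O=CC1=C(OCOC)C=C(OCOC)C(CC=C(C)C)C1=O | intermediate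
8 | 2-hydroxy-4,6-bis(methoxymethoxy)-3-(3-methylbut-2-en-1-yl)benzaldehyde | O=Cc1c(O)c(CC=C(C)C)c(OCOC)cc1OCOC | intermediate
9 | vanillin (4-hydroxy-3-methoxybenzaldehyde) | COc1cc(C=O)ccc1O | starting material
10 | 3-methoxy-4-(methoxymethoxy)benzaldehyde | COCOc1ccc(C=O)cc1OC | intermediate
11 | 4-(2,2-dibromoethenyl)-2-methoxy-1-(methoxymethoxy)benzene | COCOc1ccc(C=C(Br)Br)cc1OC | intermediate
12 | 4-(bromoethynyl)-2-methoxy-1-(methoxymethoxy)benzene | COCOc1ccc(C#CBr)cc1OC | intermediate
13 | 2-{[(Z)-2-bromo-1-[3-methoxy-4-(methoxymethoxy)phenyl]ethenyl]oxy}-4,6-bis(methoxymethoxy)-3-(3-methylbut-2-en-1-yl)benzaldehyde | O=Cc1c(O/C(=C\Br)c2ccc(OCOC)c(OC)c2)c(CC=C(C)C)c(OCOC)cc1OCOC | intermediate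
14 | 2-({1-[3-methoxy-4-(methoxymethoxy)phenyl]ethenyl}oxy)-4,6-bis(methoxymethoxy)-3-(3-methylbut-2-en-1-yl)benzaldehyde (achiral) | O=Cc1c(OC(=C)c2ccc(OCOC)c(OC)c2)c(CC=C(C)C)c(OCOC)cc1OCOC | intermediate
15 | (2S)-2-[3-methoxy-4-(methoxymethoxy)phenyl]-5,7-bis(methoxymethoxy)-8-(3-methylbut-2-en-1-yl)-2,3-dihydro-4H-chromen-4-one | COc1cc([C@@H]2CC(=O)c3c(OCOC)cc(OCOC)c(CC=C(C)C)c3O2)ccc1OCOC | intermediate
16 | (2S)-5,7-dihydroxy-2-(4-hydroxy-3-methoxyphenyl)-8-(3-methylbut-2-en-1-yl)-2,3-dihydro-4H-chromen-4-one | COc1cc([C@@H]2CC(=O)c3c(O)cc(O)c(CC=C(C)C)c3O2)ccc1O | target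

**Step count and risks**

Total step count: 11. Longest linear sequence: 7 steps (steps 1, 3, 4, 8, 9, 10, 11 from 1; equally steps 5, 6, 7, 8, 9, 10, 11 from 9).

Steps most likely to fail:

1. Step 10 (proposed new method). The acyl rhodium hydride may lose CO faster than it cyclises on this 2,6-dioxygenated aldehyde, the hydride may insert in the exo sense to give a five-membered ketone, or facial discrimination on the enol ether may be weak. The fallback uses known chemistry and closes ring C through the O1–C2 bond instead. Phenol 8 is treated with MeMgBr (2.2 equiv, THF, 0 °C) to give 1-[2-hydroxy-4,6-bis(methoxymethoxy)-3-(3-methylbut-2-en-1-yl)phenyl]ethan-1-ol F1, which is oxidised (MnO2, CH2Cl2) to 1-[2-hydroxy-4,6-bis(methoxymethoxy)-3-(3-methylbut-2-en-1-yl)phenyl]ethan-1-one F2. Claisen–Schmidt condensation of F2 with aldehyde 10 (KOH, EtOH, rt) should give (E)-1-[2-hydroxy-4,6-bis(methoxymethoxy)-3-(3-methylbut-2-en-1-yl)phenyl]-3-[3-methoxy-4-(methoxymethoxy)phenyl]prop-2-en-1-one F3, whose only free phenol is the one next to the prenyl group. Intramolecular oxa-Michael addition (NaOAc, EtOH, reflux) should then give the racemic tris-MOM flavanone F4. Preparative chiral SFC separates 15 from the (2R)-enantiomer F5, which is re-equilibrated to F4 with base (through F3) and recycled. This fallback sets out from 8 (with 10) and comes back to the route at 15.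

2. Step 8. The hindered, formyl-stabilised phenoxide may add too slowly to the electron-rich bromoalkyne, so that thermal degradation of the haloalkyne or halophilic attack takes over. The fallback forms the C–O bond at the sp3 level and makes the alkene by elimination. Wittig methylenation of 10 (Ph3PCH3Br, KOtBu, THF) gives 4-ethenyl-2-methoxy-1-(methoxymethoxy)benzene F6. NBS in aqueous acetone (0 °C) gives the bromohydrin 2-bromo-1-[3-methoxy-4-(methoxymethoxy)phenyl]ethan-1-ol F7. Mitsunobu etherification of phenol 8 with F7 (PPh3, DIAD, THF, 0 °C) gives racemic 2-{2-bromo-1-[3-methoxy-4-(methoxymethoxy)phenyl]ethoxy}-4,6-bis(methoxymethoxy)-3-(3-methylbut-2-en-1-yl)benzaldehyde F8. E2 loss of HBr (KOtBu, THF, 0 °C; the only β-hydrogen is the benzylic one) gives enol ether 14. This fallback sets out from 8 and 10 and comes back at 14, bypassing 13 and step 9.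

3. Step 3. The chelated phenoxide may attack the unsubstituted allyl terminus, or palladium may re-ionise the tertiary ether and isomerise it to the linear O-prenyl ether, which would rearrange to the wrong products in step 4. The fallback replaces π-allyl chemistry with propargylic substitution and semi-hydrogenation. Phenol 2 is O-alkylated with 3-chloro-3-methylbut-1-yne (DBU, CuCl2 cat., MeCN, 0 °C) to 2-[(2-methylbut-3-yn-2-yl)oxy]-4,6-bis(methoxymethoxy)benzaldehyde F9. Lindlar semi-hydrogenation (H2, Pd/CaCO3–Pb, quinoline, EtOAc) then gives 6. This fallback sets out from 2 and comes back at 6.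

**Further compounds**

F1 | step 10 | 1-[2-hydroxy-4,6-bis(methoxymethoxy)-3-(3-methylbut-2-en-1-yl)phenyl]ethan-1-ol (racemic) | CC(O)c1c(O)c(CC=C(C)C)c(OCOC)cc1OCOC
F2 | step 10 | 1-[2-hydroxy-4,6-bis(methoxymethoxy)-3-(3-methylbut-2-en-1-yl)phenyl]ethan-1-one | CC(=O)c1c(O)c(CC=C(C)C)c(OCOC)cc1OCOC
F3 | step 10 | (E)-1-[2-hydroxy-4,6-bis(methoxymethoxy)-3-(3-methylbut-2-en-1-yl)phenyl]-3-[3-methoxy-4-(methoxymethoxy)phenyl]prop-2-en-1-one | COCOc1ccc(/C=C/C(=O)c2c(O)c(CC=C(C)C)c(OCOC)cc2OCOC)cc1OC
F4 | step 10 | racemic 2-[3-methoxy-4-(methoxymethoxy)phenyl]-5,7-bis(methoxymethoxy)-8-(3-methylbut-2-en-1-yl)-2,3-dihydro-4H-chromen-4-one | COc1cc(C2CC(=O)c3c(OCOC)cc(OCOC)c(CC=C(C)C)c3O2)ccc1OCOC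
F5 | step 10 | (2R)-2-[3-methoxy-4-(methoxymethoxy)phenyl]-5,7-bis(methoxymethoxy)-8-(3-methylbut-2-en-1-yl)-2,3-dihydro-4H-chromen-4-one | COc1cc([C@H]2CC(=O)c3c(OCOC)cc(OCOC)c(CC=C(C)C)c3O2)ccc1OCOC
F6 | step 8 | 4-ethenyl-2-methoxy-1-(methoxymethoxy)benzene | COCOc1ccc(C=C)cc1OC
F7 | step 8 | 2-bromo-1-[3-methoxy-4-(methoxymethoxy)phenyl]ethan-1-ol (racemic) | COCOc1ccc(C(O)CBr)cc1OC
F8 | step 8 | 2-{2-bromo-1-[3-methoxy-4-(methoxymethoxy)phenyl]ethoxy}-4,6-bis(methoxymethoxy)-3-(3-methylbut-2-en-1-yl)benzaldehyde (racemic) | O=Cc1c(OC(CBr)c2ccc(OCOC)c(OC)c2)c(CC=C(C)C)c(OCOC)cc1OCOC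
F9 | step 3 | 2-[(2-methylbut-3-yn-2-yl)oxy]-4,6-bis(methoxymethoxy)benzaldehyde | O=Cc1c(OC(C)(C)C#C)cc(OCOC)cc1OCOC
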